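**Retrosynthetic overview**
1. Target 29 ← global desilylation of tetrakis-TES ether 28.
2. 28 ← intramolecular oxa-Diels–Alder of 1,3-diacylallene 27 (O=C3–C4=C4a as heterodiene, tethered vinyl as dienophile); the carbocycle and the pyran ring close in the same step.
3. 27 ← ynedione 26 ← three-component union of enal 12, a C3 linchpin (propargyl bromide 22) and Weinreb amide 21.
4. 12 ← D-isoleucine 1 (C5' bought, C4' after inversion, C3' by chelation-controlled MeMgBr addition to an ynone).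
5. 21 ← (S)-3-hydroxy-γ-butyrolactone 13 (C8 bought, C7 by two trans-selective lactone enolate reactions; C8a arises in the cycloaddition).

Assumption: 1, 6, 13 and 22 are bought. Centres that are destroyed later (acetal carbon of 11, carbinol C9 of 25, allene axis of 27) are carried as mixtures and left undefined in the SMILES. The C8a outcome of step 14 is a conformational prediction, not a precedented result.

**Step 1**
Reactants: 1 D-isoleucine
Product: 2 (2R,3R)-2-hydroxy-3-methylpentanoic acid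
Conditions: NaNO2, 1 M H2SO4, 0 °C to rt
Reagents that add atoms: water, O
Why: Diazotisation of the α-amino acid and hydrolysis via the α-lactone (double inversion) replaces NH2 by OH with retention at C2.

**Step 2**
Reactants: 2 (2R,3R)-2-hydroxy-3-methylpentanoic acid
Product: 3 (2R,3R)-2-hydroxy-N-methoxy-N,3-dimethylpentanamide
Conditions: MeNHOMe·HCl, EDC·HCl, HOBt, N-methylmorpholine, CH2Cl2, 0 °C to rt
Reagents that add atoms: N,O-dimethylhydroxylamine hydrochloride, CNOC.Cl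
Why: Carbodiimide amide coupling gives the Weinreb amide without touching either stereocentre.

**Step 3**
Reactants: 3 (2R,3R)-2-hydroxy-N-methoxy-N,3-dimethylpentanamide
Product: 5 (2S,3R)-2-hydroxy-N-methoxy-N,3-dimethylpentanamide, via 4-nitrobenzoate 4 (not isolated)
Conditions: 4-O2NC6H4CO2H, PPh3, DIAD, THF, 0 °C to rt; then K2CO3 (cat.), MeOH, rt
Reagents that add atoms: 4-nitrobenzoic acid, OC(=O)c1ccc(cc1)[N+](=O)[O-]
Why: Mitsunobu esterification displaces the activated α-hydroxyl with clean SN2 inversion (C2 becomes S) and methanolysis frees the alcohol.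

**Step 4**
Reactants: 5 (2S,3R)-2-hydroxy-N-methoxy-N,3-dimethylpentanamide; 6 3,3-diethoxyprop-1-yne
Product: 8 (5S,6R)-1,1-diethoxy-5-hydroxy-6-methyloct-2-yn-4-one, via lithium acetylide 7 (not isolated)
Conditions: 6 (3 equiv), n-BuLi, THF, −78 °C; then 5, −78 to −10 °C; cold aq. NH4Cl
Reagents that add atoms: none
Why: Weinreb ketone synthesis; the chelated tetrahedral intermediate stops at the ynone and the first equivalent of acetylide only deprotonates the hydroxyl.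

**Step 5**
Reactants: 8 (5S,6R)-1,1-diethoxy-5-hydroxy-6-methyloct-2-yn-4-one
Product: 9 (4R,5S,6R)-1,1-diethoxy-4,6-dimethyloct-2-yne-4,5-diol
Conditions: MeMgBr (4 equiv), THF, −78 °C
Reagents that add atoms: methylmagnesium bromide, C[Mg]Br
Why: Cram-chelate Grignard addition; the magnesium alkoxide chelates the ketone and methyl enters from the face of the C5 hydrogen, giving the anti (erythro) diol with C4 = R.

**Step 6**
Reactants: 9 (4R,5S,6R)-1,1-diethoxy-4,6-dimethyloct-2-yne-4,5-diol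
Product: 10 (2E,4R,5S,6R)-1,1-diethoxy-4,6-dimethyloct-2-ene-4,5-diol
Conditions: NaAlH2(OCH2CH2OMe)2, THF, 0 °C to rt; aq. KNaC4H4O6
Reagents that add atoms: none
Why: Alkoxide-directed trans-hydroalumination of the propargylic alcohol gives the (E)-alkene only, and the acetal survives as in the classical 4-hydroxy-2-enal syntheses.

**Step 7**
Reactants: 10 (2E,4R,5S,6R)-1,1-diethoxy-4,6-dimethyloct-2-ene-4,5-diol
Product: 12 (2E,4R,5S,6R)-4,6-dimethyl-4,5-bis[(triethylsilyl)oxy]oct-2-enal, via lutidinium salt 11 (not isolated)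
Conditions: Et3SiOTf (5 equiv), 2,6-lutidine (7 equiv), CH2Cl2, 0 °C; then H2O
Reagents that add atoms: triethylsilyl triflate, CC[Si](CC)(CC)OS(=O)(=O)C(F)(F)F; water, O
Why: Silyl triflate silylates both hydroxyls and converts the aldehyde acetal into a pyridinium N,O-acetal (Fujioka-type acetal cleavage) that water hydrolyses to the enal.

**Step 8**
Reactants: 13 (S)-3-hydroxy-γ-butyrolactone [(4S)-4-hydroxyoxolan-2-one]
Product: 15 (3S,4S)-4-hydroxy-3-methyloxolan-2-one, via lactone dianion 14 (not isolated)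
Conditions: LiN(i-Pr)2 (2.2 equiv), THF/HMPA, −78 to −40 °C; then MeI
Reagents that add atoms: iodomethane, CI
Why: Fráter–Seebach-type alkylation of the alkoxide–enolate dianion; methyl enters anti to the C4 oxygen (trans product).

**Step 9**
Reactants: 15 (3S,4S)-4-hydroxy-3-methyloxolan-2-one
Product: 17 (3S,4R)-3,4-dihydroxy-3-methyloxolan-2-one, via lactone dianion 16 (not isolated)
Conditions: LiN(i-Pr)2 (2.3 equiv), THF, −78 °C; then MoO5·pyridine·HMPA, −78 to −40 °C; aq. Na2SO3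
Reagents that add atoms: MoO5·pyridine·HMPA, O=[Mo]12(OO1)OO2.c1ccncc1.CN(C)P(=O)(N(C)C)N(C)C
Why: Vedejs enolate hydroxylation; oxygen is delivered anti to the C4 alkoxide, so the new tertiary OH is trans to the C4 OH and the methyl ends up cis to it.

**Step 10**
Reactants: 17 (3S,4R)-3,4-dihydroxy-3-methyloxolan-2-one
Product: 18 (3S,4R)-3-methyl-3,4-bis[(triethylsilyl)oxy]oxolan-2-one
Conditions: Et3SiOTf (2.5 equiv), 2,6-lutidine, CH2Cl2, 0 °C to rt
Reagents that add atoms: triethylsilyl triflate, CC[Si](CC)(CC)OS(=O)(=O)C(F)(F)F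
Why: Silyl triflate silylation protects the secondary and the hindered tertiary hydroxyl as separate, non-cyclic ethers.

**Step 11**
Reactants: 18 (3S,4R)-3-methyl-3,4-bis[(triethylsilyl)oxy]oxolan-2-one
Product: 19 (2S,3R)-4-hydroxy-N-methoxy-N,2-dimethyl-2,3-bis[(triethylsilyl)oxy]butanamide
Conditions: MeNHOMe·HCl, AlMe3, CH2Cl2, 0 °C to rt; aq. KNaC4H4O6
Reagents that add atoms: N,O-dimethylhydroxylamine hydrochloride, CNOC.Cl
Why: Weinreb aminolysis of the lactone with the aluminium amide opens the ring at the acyl carbon and frees the primary alcohol as a covalent aluminium alkoxide, which disfavours silyl migration.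

**Step 12**
Reactants: 19 (2S,3R)-4-hydroxy-N-methoxy-N,2-dimethyl-2,3-bis[(triethylsilyl)oxy]butanamide
Product: 21 (2S,3R)-N-methoxy-N,2-dimethyl-2,3-bis[(triethylsilyl)oxy]pent-4-enamide, via aldehyde 20 (not isolated)
Conditions: Dess–Martin periodinane, NaHCO3, CH2Cl2, 0 °C to rt; filter, concentrate; then Ph3PCH3Br, KN(SiMe3)2, THF, −78 to 0 °C
Reagents that add atoms: methyltriphenylphosphonium bromide, C[P+](c1ccccc1)(c1ccccc1)c1ccccc1.[Br-]
Why: Dess–Martin oxidation followed by Wittig methylenation of the crude α-silyloxy aldehyde installs the vinyl group; the Weinreb amide is inert to the ylide.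

**Step 13**
Reactants: 12 (2E,4R,5S,6R)-4,6-dimethyl-4,5-bis[(triethylsilyl)oxy]oct-2-enal; 22 propargyl bromide (3-bromoprop-1-yne); 21 (2S,3R)-N-methoxy-N,2-dimethyl-2,3-bis[(triethylsilyl)oxy]pent-4-enamide
Product: 25 (3R,4S,10E,12R,13S,14R)-9-hydroxy-4,12,14-trimethyl-3,4,12,13-tetrakis[(triethylsilyl)oxy]hexadeca-1,10-dien-6-yn-5-one (both C9 epimers), via 1,3-dilithiopropyne 23 (not isolated), via dilithio adduct 24 (not isolated)
Conditions: 22 (1.3 equiv), n-BuLi (2.6 equiv), TMEDA, Et2O, −78 °C; then 12 (1.0 equiv), −78 °C; then 21 (1.6 equiv), −78 to 0 °C; aq. NH4Cl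
Reagents that add atoms: none
Why: Sequential trapping of 1,3-dilithiopropyne: the propargylic terminus adds 1,2 to the non-enolisable enal, and the remaining acetylide acylates the Weinreb amide (Weinreb ketone synthesis) without over-addition.

**Step 14**
Reactants: 25 (3R,4S,10E,12R,13S,14R)-9-hydroxy-4,12,14-trimethyl-3,4,12,13-tetrakis[(triethylsilyl)oxy]hexadeca-1,10-dien-6-yn-5-one
Product: 28 (7S,8R,8aS)-3-[(1E,3R,4S,5R)-3,5-dimethyl-3,4-bis(triethylsilyloxy)hept-1-en-1-yl]-7-methyl-7,8-bis(triethylsilyloxy)-1,7,8,8a-tetrahydro-6H-isochromen-6-one, via ynedione 26 (not isolated), via diacylallene 27 (not isolated)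
Conditions: Dess–Martin periodinane, NaHCO3, CH2Cl2, 0 °C to rt; filter, concentrate; then Et3N (0.2 equiv), BHT, PhMe (0.005 M), 80 °C
Reagents that add atoms: none
Why: Dess–Martin oxidation gives skipped ynedione 26, Et3N isomerises it to 1,3-diacylallene 27, and an intramolecular inverse-electron-demand oxa-Diels–Alder (O=C3–C4=C4a with the tethered vinyl) closes both rings; C8a is set by C8 through a half-chair tether with the two silyloxy groups trans-diaxial, the C7 methyl equatorial and the allylic C8–O bond inside, which puts H-8a cis to H-8.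

**Step 15**
Reactants: 28 tetrakis-TES ether
Product: 29 (7S,8R,8aS)-3-[(1E,3R,4S,5R)-3,4-dihydroxy-3,5-dimethylhept-1-en-1-yl]-7,8-dihydroxy-7-methyl-1,7,8,8a-tetrahydro-6H-isochromen-6-one (target)
Conditions: HF·pyridine, pyridine, THF, 0 °C to rt
Reagents that add atoms: none
Why: Buffered fluoride desilylation removes all four triethylsilyl ethers without strong acid or base, so the tertiary allylic alcohol, the α-ketol and the epimerisable C8a survive.

**Compound list**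
1 | D-isoleucine | CC[C@@H](C)[C@@H](N)C(=O)O | starting material
2 | (2R,3R)-2-hydroxy-3-methylpentanoic acid | CC[C@@H](C)[C@@H](O)C(=O)O | intermediate
3 | (2R,3R)-2-hydroxy-N-methoxy-N,3-dimethylpentanamide | CC[C@@H](C)[C@@H](O)C(=O)N(C)OC | intermediate
4 | (2S,3R)-1-[methoxy(methyl)amino]-3-methyl-1-oxopentan-2-yl 4-nitrobenzoate | CC[C@@H](C)[C@H](OC(=O)c1ccc(cc1)[N+](=O)[O-])C(=O)N(C)OC | intermediate (not isolated)
5 | (2S,3R)-2-hydroxy-N-methoxy-N,3-dimethylpentanamide | CC[C@@H](C)[C@H](O)C(=O)N(C)OC | intermediate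
6 | 3,3-diethoxyprop-1-yne | C#CC(OCC)OCC | starting material
7 | lithium 3,3-diethoxyprop-1-yn-1-ide | [Li]C#CC(OCC)OCC | intermediate (not isolated)
8 | (5S,6R)-1,1-diethoxy-5-hydroxy-6-methyloct-2-yn-4-one | CC[C@@H](C)[C@H](O)C(=O)C#CC(OCC)OCC | intermediate
9 | (4R,5S,6R)-1,1-diethoxy-4,6-dimethyloct-2-yne-4,5-diol | CC[C@@H](C)[C@H](O)[C@](C)(O)C#CC(OCC)OCC | intermediate
10 | (2E,4R,5S,6R)-1,1-diethoxy-4,6-dimethyloct-2-ene-4,5-diol | CC[C@@H](C)[C@H](O)[C@](C)(O)/C=C/C(OCC)OCC | intermediate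
11 | 1-[(2E,4R,5S,6R)-1-ethoxy-4,6-dimethyl-4,5-bis(triethylsilyloxy)oct-2-en-1-yl]-2,6-dimethylpyridinium triflate | CC[C@@H](C)[C@H](O[Si](CC)(CC)CC)[C@](C)(O[Si](CC)(CC)CC)/C=C/C(OCC)[n+]1c(C)cccc1C.[O-]S(=O)(=O)C(F)(F)F | intermediate (not isolated)
12 | (2E,4R,5S,6R)-4,6-dimethyl-4,5-bis[(triethylsilyl)oxy]oct-2-enal | CC[C@@H](C)[C@H](O[Si](CC)(CC)CC)[C@](C)(O[Si](CC)(CC)CC)/C=C/C=O | intermediate
13 | (S)-3-hydroxy-γ-butyrolactone, (4S)-4-hydroxyoxolan-2-one | O=C1C[C@H](O)CO1 | starting material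
14 | dilithium alkoxide–enolate of 13 | [Li]OC1=C[C@H](O[Li])CO1 | intermediate (not isolated)
15 | (3S,4S)-4-hydroxy-3-methyloxolan-2-one | O=C1[C@@H](C)[C@H](O)CO1 | intermediate
16 | dilithium alkoxide–enolate of 15 | [Li]OC1=C(C)[C@H](O[Li])CO1 | intermediate (not isolated)
17 | (3S,4R)-3,4-dihydroxy-3-methyloxolan-2-one | O=C1[C@@](C)(O)[C@H](O)CO1 | intermediate
18 | (3S,4R)-3-methyl-3,4-bis[(triethylsilyl)oxy]oxolan-2-one | O=C1[C@@](C)(O[Si](CC)(CC)CC)[C@H](O[Si](CC)(CC)CC)CO1 | intermediate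
19 | (2S,3R)-4-hydroxy-N-methoxy-N,2-dimethyl-2,3-bis[(triethylsilyl)oxy]butanamide | CON(C)C(=O)[C@@](C)(O[Si](CC)(CC)CC)[C@H](O[Si](CC)(CC)CC)CO | intermediate
20 | (2S,3S)-N-methoxy-N,2-dimethyl-4-oxo-2,3-bis[(triethylsilyl)oxy]butanamide | CON(C)C(=O)[C@@](C)(O[Si](CC)(CC)CC)[C@H](O[Si](CC)(CC)CC)C=O | intermediate (not isolated)
21 | (2S,3R)-N-methoxy-N,2-dimethyl-2,3-bis[(triethylsilyl)oxy]pent-4-enamide | CON(C)C(=O)[C@@](C)(O[Si](CC)(CC)CC)[C@H](O[Si](CC)(CC)CC)C=C | intermediate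
22 | propargyl bromide, 3-bromoprop-1-yne | C#CCBr | starting material
23 | 1,3-dilithiopropyne | [Li]CC#C[Li] | intermediate (not isolated)
24 | dilithium alkoxide–acetylide of (5E,7R,8S,9R)-7,9-dimethyl-7,8-bis[(triethylsilyl)oxy]undec-5-en-1-yn-4-ol | CC[C@@H](C)[C@H](O[Si](CC)(CC)CC)[C@](C)(O[Si](CC)(CC)CC)/C=C/C(O[Li])CC#C[Li] | intermediate (not isolated)
25 | (3R,4S,10E,12R,13S,14R)-9-hydroxy-4,12,14-trimethyl-3,4,12,13-tetrakis[(triethylsilyl)oxy]hexadeca-1,10-dien-6-yn-5-one | CC[C@@H](C)[C@H](O[Si](CC)(CC)CC)[C@](C)(O[Si](CC)(CC)CC)/C=C/C(O)CC#CC(=O)[C@@](C)(O[Si](CC)(CC)CC)[C@H](O[Si](CC)(CC)CC)C=C | intermediate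
26 | (3R,4S,10E,12R,13S,14R)-4,12,14-trimethyl-3,4,12,13-tetrakis[(triethylsilyl)oxy]hexadeca-1,10-dien-6-yne-5,9-dione | CC[C@@H](C)[C@H](O[Si](CC)(CC)CC)[C@](C)(O[Si](CC)(CC)CC)/C=C/C(=O)CC#CC(=O)[C@@](C)(O[Si](CC)(CC)CC)[C@H](O[Si](CC)(CC)CC)C=C | intermediate (not isolated)
27 | (3R,4S,10E,12R,13S,14R)-4,12,14-trimethyl-3,4,12,13-tetrakis[(triethylsilyl)oxy]hexadeca-1,6,7,10-tetraene-5,9-dione | CC[C@@H](C)[C@H](O[Si](CC)(CC)CC)[C@](C)(O[Si](CC)(CC)CC)/C=C/C(=O)C=C=CC(=O)[C@@](C)(O[Si](CC)(CC)CC)[C@H](O[Si](CC)(CC)CC)C=C | intermediate (not isolated)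
28 | (7S,8R,8aS)-3-[(1E,3R,4S,5R)-3,5-dimethyl-3,4-bis(triethylsilyloxy)hept-1-en-1-yl]-7-methyl-7,8-bis(triethylsilyloxy)-1,7,8,8a-tetrahydro-6H-isochromen-6-one | CC[C@@H](C)[C@H](O[Si](CC)(CC)CC)[C@](C)(O[Si](CC)(CC)CC)/C=C/C1=CC2=CC(=O)[C@@](C)(O[Si](CC)(CC)CC)[C@H](O[Si](CC)(CC)CC)[C@@H]2CO1 | intermediate
29 | (7S,8R,8aS)-3-[(1E,3R,4S,5R)-3,4-dihydroxy-3,5-dimethylhept-1-en-1-yl]-7,8-dihydroxy-7-methyl-1,7,8,8a-tetrahydro-6H-isochromen-6-one | CC[C@@H](C)[C@H](O)[C@](C)(O)/C=C/C1=CC2=CC(=O)[C@@](C)(O)[C@H](O)[C@@H]2CO1 | target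

**Step count**
Total: 15 steps. Longest linear sequence: 10 steps (steps 1–7, then 13–15); the lactone branch (steps 8–12) is 5 steps.

**Steps most likely to fail, with fallbacks**

Step 14 (oxidation / allene formation / oxa-Diels–Alder). The dienophile is an unactivated terminal alkene and must bond through its internal carbon, and the C8a outcome rests on a conformational argument. Fallback: use a donor-substituted, polarity-matched dienophile. Set out from 19: oxidise to 20 as in step 12, then run the Wittig reaction with Ph3P=CHSPh (from the phosphonium chloride and n-BuLi) to give (2S,3R)-N-methoxy-N,2-dimethyl-5-(phenylsulfanyl)-2,3-bis[(triethylsilyl)oxy]pent-4-enamide F1. Couple F1 with 12 and 22 through 23 and 24 exactly as in step 13 to give the 1-(phenylsulfanyl) hydroxy ynone F2. Dess–Martin oxidation gives the 1-(phenylsulfanyl) ynedione F3 and Et3N the 1-(phenylsulfanyl) diacylallene F4. The nucleophilic β-carbon of the vinyl sulfide now attacks C4a in a fast hetero-Diels–Alder reaction, giving the 1-(phenylsulfanyl) bicycle F5. Radical desulfurisation (Bu3SnH, AIBN, benzene, 80 °C) rejoins the route at 28.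

Step 13 (one-pot three-component coupling). The stoichiometry of the dilithio reagent is hard to control and the Weinreb amide is hindered. Fallback: a stepwise union. Set out from 12: Barbier propargylation (Zn dust, 22, THF/aq. NH4Cl, 0 °C) gives (5E,7R,8S,9R)-7,9-dimethyl-7,8-bis[(triethylsilyl)oxy]undec-5-en-1-yn-4-ol F6, which is isolated and purified. Exactly 2 equivalents of n-BuLi (THF, −78 °C) regenerate 24, and addition of 21 (1.1 equiv) rejoins the route at 25.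

Step 5 (Grignard addition to the unprotected α-hydroxy ynone). The alkoxide can cyclise onto the ynone to a furanone, and MeMgBr can add in conjugate fashion. Fallback: chelation through an ether instead of the free alkoxide. Set out from 5: 4-methoxybenzyl trichloroacetimidate with La(OTf)3 (cat.) gives (2S,3R)-N-methoxy-2-[(4-methoxybenzyl)oxy]-N,3-dimethylpentanamide F7. Acylation of 7 gives (5S,6R)-1,1-diethoxy-5-[(4-methoxybenzyl)oxy]-6-methyloct-2-yn-4-one F8. MeMgBr in Et2O/CH2Cl2 at −78 °C adds under chelation by the benzyl ether oxygen to give (4R,5S,6R)-1,1-diethoxy-5-[(4-methoxybenzyl)oxy]-4,6-dimethyloct-2-yn-4-ol F9. DDQ in CH2Cl2/pH 7 buffer removes the ether and rejoins the route at 9.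

**Further compounds**
F1 | step 14 | (2S,3R)-N-methoxy-N,2-dimethyl-5-(phenylsulfanyl)-2,3-bis[(triethylsilyl)oxy]pent-4-enamide (E/Z) | CON(C)C(=O)[C@@](C)(O[Si](CC)(CC)CC)[C@H](O[Si](CC)(CC)CC)C=CSc1ccccc1
F2 | step 14 | (3R,4S,10E,12R,13S,14R)-9-hydroxy-4,12,14-trimethyl-1-(phenylsulfanyl)-3,4,12,13-tetrakis[(triethylsilyl)oxy]hexadeca-1,10-dien-6-yn-5-one | CC[C@@H](C)[C@H](O[Si](CC)(CC)CC)[C@](C)(O[Si](CC)(CC)CC)/C=C/C(O)CC#CC(=O)[C@@](C)(O[Si](CC)(CC)CC)[C@H](O[Si](CC)(CC)CC)C=CSc1ccccc1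
F3 | step 14 | (3R,4S,10E,12R,13S,14R)-4,12,14-trimethyl-1-(phenylsulfanyl)-3,4,12,13-tetrakis[(triethylsilyl)oxy]hexadeca-1,10-dien-6-yne-5,9-dione | CC[C@@H](C)[C@H](O[Si](CC)(CC)CC)[C@](C)(O[Si](CC)(CC)CC)/C=C/C(=O)CC#CC(=O)[C@@](C)(O[Si](CC)(CC)CC)[C@H](O[Si](CC)(CC)CC)C=CSc1ccccc1
F4 | step 14 | (3R,4S,10E,12R,13S,14R)-4,12,14-trimethyl-1-(phenylsulfanyl)-3,4,12,13-tetrakis[(triethylsilyl)oxy]hexadeca-1,6,7,10-tetraene-5,9-dione | CC[C@@H](C)[C@H](O[Si](CC)(CC)CC)[C@](C)(O[Si](CC)(CC)CC)/C=C/C(=O)C=C=CC(=O)[C@@](C)(O[Si](CC)(CC)CC)[C@H](O[Si](CC)(CC)CC)C=CSc1ccccc1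
F5 | step 14 | (7S,8R,8aR)-3-[(1E,3R,4S,5R)-3,5-dimethyl-3,4-bis(triethylsilyloxy)hept-1-en-1-yl]-7-methyl-1-(phenylsulfanyl)-7,8-bis(triethylsilyloxy)-1,7,8,8a-tetrahydro-6H-isochromen-6-one (C1 epimers) | CC[C@@H](C)[C@H](O[Si](CC)(CC)CC)[C@](C)(O[Si](CC)(CC)CC)/C=C/C1=CC2=CC(=O)[C@@](C)(O[Si](CC)(CC)CC)[C@H](O[Si](CC)(CC)CC)[C@@H]2C(Sc3ccccc3)O1
F6 | step 13 | (5E,7R,8S,9R)-7,9-dimethyl-7,8-bis[(triethylsilyl)oxy]undec-5-en-1-yn-4-ol | CC[C@@H](C)[C@H](O[Si](CC)(CC)CC)[C@](C)(O[Si](CC)(CC)CC)/C=C/C(O)CC#C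
F7 | step 5 | (2S,3R)-N-methoxy-2-[(4-methoxybenzyl)oxy]-N,3-dimethylpentanamide | CC[C@@H](C)[C@H](OCc1ccc(OC)cc1)C(=O)N(C)OC
F8 | step 5 | (5S,6R)-1,1-diethoxy-5-[(4-methoxybenzyl)oxy]-6-methyloct-2-yn-4-one | CC[C@@H](C)[C@H](OCc1ccc(OC)cc1)C(=O)C#CC(OCC)OCC
F9 | step 5 | (4R,5S,6R)-1,1-diethoxy-5-[(4-methoxybenzyl)oxy]-4,6-dimethyloct-2-yn-4-ol | CC[C@@H](C)[C@H](OCc1ccc(OC)cc1)[C@](C)(O)C#CC(OCC)OCC
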